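## Retrosynthetic overview

1. Gravicycle ⇐ its tris‑MOM ether by global deprotection.
2. Tris‑MOM macrocycle ⇐ open‑chain ω‑bromoalkyl aryl aldehyde. The C1–C2 bond, the 22‑membered ring and the (R)‑carbinol are made together in an enantioselective Co/Cr radical–polar crossover macrocyclisation (primary alkyl radical → chiral alkyl–Cr(III) → ArCHO).
3. Seco‑aldehyde ⇐ diaryl ether (ArBr → ArCHO) ⇐ Chan–Lam union of a ring‑A boronic acid with a 2,6‑disubstituted ring‑B phenol.
4. Ring‑A boronic acid ⇐ 3‑bromophenol + C13 chain (C7 + C6) by B‑alkyl Suzuki coupling and Ir C–H borylation. Ring‑B phenol ⇐ resorcinol by directed metalation/oxidation and para‑bromination.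
5. Ring order: both arenes are bought as arenes; the macrocycle is the only ring formed, in the last C–C bond‑forming step.

Assumption: C1 of the target is (R) as read from the SMILES, and one‑pot sequences with a single work‑up are counted as one step.

## Route

**Step 1**
Reactants: 1 resorcinol
Product: 2 1,3‑bis(methoxymethoxy)benzene
Conditions: NaH, MOMCl, DMF, 0 °C → rt
Reagents that add atoms: chloromethyl methyl ether (MOMCl), COCCl
Why: Williamson‑type O‑alkylation (MOM protection); the MOM groups later direct the metalation.

**Step 2**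
Reactants: 2 1,3‑bis(methoxymethoxy)benzene
Product: 3 2,6‑bis(methoxymethoxy)phenol
Conditions: n‑BuLi, THF, 0 °C → rt; B(OMe)3, −78 °C → rt; H2O2, aq NaOH, 0 °C
Reagents that add atoms: hydrogen peroxide, OO (phenolic oxygen)
Why: Directed ortho‑metalation at C2, the position flanked by both OMOM groups, then borylation–oxidation under basic conditions that leave MOM intact.

**Step 3**
Reactants: 3 2,6‑bis(methoxymethoxy)phenol
Product: 4 4‑bromo‑2,6‑bis(methoxymethoxy)phenol
Conditions: NBS (1.0 equiv), cat. NaH, CHCl3, −45 °C → rt
Reagents that add atoms: N‑bromosuccinimide, O=C1CCC(=O)N1Br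
Why: Electrophilic aromatic bromination; the phenol(ate) is the strongest donor and both ortho positions are blocked, so bromine enters para to OH, as in the para‑bromination of 2,6‑dimethoxyphenol.

**Step 4**
Reactants: 5 3‑bromophenol
Product: 6 1‑bromo‑3‑(methoxymethoxy)benzene
Conditions: MOMCl, i‑Pr2NEt, CH2Cl2, 0 °C → rt
Reagents that add atoms: chloromethyl methyl ether (MOMCl), COCCl
Why: Standard MOM protection of a phenol; masks the ring‑A OH for the later Chan–Lam step.

**Step 5**
Reactants: 7 7‑bromohept‑1‑ene; 8 1,6‑dibromohexane (3 equiv)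
Product: 9 13‑bromotridec‑1‑ene
Conditions: 7, Mg, THF; then add to 8, Li2CuCl4 (3 mol%), THF, −10 °C → rt
Reagents that add atoms: none
Why: Kochi–Tamura Cu‑catalysed sp3–sp3 Grignard/alkyl bromide coupling; excess dibromide enforces mono‑substitution, and the 6‑heptenyl Grignard does not cyclise.

**Step 6**
Reactants: 9 13‑bromotridec‑1‑ene; 6 1‑bromo‑3‑(methoxymethoxy)benzene
Product: 10 1‑(13‑bromotridecyl)‑3‑(methoxymethoxy)benzene
Conditions: 9, 9‑BBN, THF, rt; then 6, PdCl2(dppf) (3 mol%), aq K3PO4, THF/DMF, 50 °C
Reagents that add atoms: none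
Why: Anti‑Markovnikov hydroboration then B‑alkyl Suzuki–Miyaura coupling; Pd(dppf) does not insert into the unactivated primary C–Br, so the ω‑bromide survives.

**Step 7**
Reactants: 10 1‑(13‑bromotridecyl)‑3‑(methoxymethoxy)benzene
Product: 11 [3‑(13‑bromotridecyl)‑5‑(methoxymethoxy)phenyl]boronic acid
Conditions: B2pin2, [Ir(OMe)(cod)]2 (1.5 mol%), dtbpy (3 mol%), THF, 80 °C; then NaIO4, aq NH4OAc, acetone/H2O, rt
Reagents that add atoms: bis(pinacolato)diboron, CC1(C)OB(OC1(C)C)B1OC(C)(C)C(C)(C)O1 (boron); water, O (B–OH oxygens)
Why: Sterically controlled Ir‑catalysed C–H borylation; in a 1,3‑disubstituted arene only C5 has no ortho substituent, and in‑pot periodate cleavage of the pinacol ester gives the boronic acid needed for a room‑temperature Chan–Lam coupling.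

**Step 8**
Reactants: 11 [3‑(13‑bromotridecyl)‑5‑(methoxymethoxy)phenyl]boronic acid (1.5 equiv); 4 4‑bromo‑2,6‑bis(methoxymethoxy)phenol
Product: 12 5‑bromo‑2‑[3‑(13‑bromotridecyl)‑5‑(methoxymethoxy)phenoxy]‑1,3‑bis(methoxymethoxy)benzene
Conditions: Cu(OAc)2 (1.5 equiv), pyridine (5 equiv), 4 Å MS, CH2Cl2, air, rt, 48 h
Reagents that add atoms: none
Why: Chan–Evans–Lam oxidative O‑arylation; it runs at rt without strong base, so the aryl bromide, alkyl bromide and MOM groups are untouched, and it is precedented for 2,6‑disubstituted phenols (diiodotyrosine‑type ethers).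

**Step 9**
Reactants: 12 the dibromo diaryl ether
Product: 13 4‑[3‑(13‑bromotridecyl)‑5‑(methoxymethoxy)phenoxy]‑3,5‑bis(methoxymethoxy)benzaldehyde
Conditions: n‑BuLi (1.05 equiv), THF, −78 °C, 10 min; DMF, −78 → 0 °C; aq NH4Cl
Reagents that add atoms: N,N‑dimethylformamide, CN(C)C=O (formyl C and O)
Why: Aryl Br–Li exchange at −78 °C is far faster than attack on a primary alkyl bromide (Parham‑type selectivity; the substrate bromide is no more reactive than the n‑BuBr by‑product) or MOM‑directed deprotonation, and the aryllithium is trapped by DMF (Bouveault formylation).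

**Step 10 (key step)**
Reactants: 13 the ω‑bromoalkyl seco‑aldehyde
Product: 14 tris‑MOM gravicycle: the 22‑membered meta,para‑cyclophane with an (R)‑benzylic alcohol at C1, ring A carrying one OMOM and ring B carrying two OMOM groups flanking the diaryl ether oxygen
Conditions: CrCl2 (3 equiv), Kishi oxazoline–sulfonamide ligand L* (3.3 equiv, enantiomer giving Re‑face addition), proton sponge, CoPc (10 mol%), NaI (3 equiv), LiCl, MeCN/DME, rt; 13 added by syringe pump over 24 h (final 2 mM); aq work‑up
Reagents that add atoms: none
Why: Proposed new method: an intramolecular, enantioselective Takai–Kishi Co/Cr alkyl halide–aldehyde coupling (alkyl‑NHK) used as a macrocyclisation. Co(I)Pc, formed by Cr(II), displaces the primary bromide (or the iodide formed in situ with NaI), and homolysis of the alkyl–Co(III) bond releases the primary C13 radical. That radical is captured at near diffusion rate by the chiral Cr(II)–sulfonamide complex. The resulting alkyl–Cr(III) species is persistent (no fast β‑H loss, inert to ethers and MOM), so it has time to reach the aldehyde at 2 mM. It adds to the Re face of the ArCHO inside the ligand sphere, closing the 22‑membered ring and setting C1 as (R) in one event. The ligand enantiomer is fixed beforehand on a 3,4,5‑trialkoxybenzaldehyde/1‑iodododecane model, and the product is checked by Mosher analysis. Closest known reactions: Takai's CoPc/B12–CrCl2 alkylation of aldehydes with alkyl halides, Kishi's catalytic asymmetric Co/Cr alkyl iodide–aldehyde coupling with the same ligand class, and Ni/Cr NHK macrocyclisations.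

**Step 11**
Reactants: 14 tris‑MOM gravicycle
Product: 15 gravicycle
Conditions: TMSOTf, 2,2′‑bipyridyl, CH2Cl2, 0 °C → rt; then H2O/THF, rt
Reagents that add atoms: none
Why: Fujioka‑type cleavage of aromatic MOM ethers via bipyridinium intermediates to aryl TMS ethers, hydrolysed on the water quench (together with any O‑TMS on the alcohol); the buffered, non‑protic medium avoids ionising the p‑aryloxybenzylic (R)‑alcohol, so the stereocentre is not scrambled.

## Compound list

1 | resorcinol | Oc1cccc(O)c1 | starting material
2 | 1,3‑bis(methoxymethoxy)benzene | COCOc1cccc(OCOC)c1 | intermediate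
3 | 2,6‑bis(methoxymethoxy)phenol | COCOc1cccc(OCOC)c1O | intermediate
4 | 4‑bromo‑2,6‑bis(methoxymethoxy)phenol | COCOc1cc(Br)cc(OCOC)c1O | intermediate
5 | 3‑bromophenol | Oc1cccc(Br)c1 | starting material
6 | 1‑bromo‑3‑(methoxymethoxy)benzene | COCOc1cccc(Br)c1 | intermediate
7 | 7‑bromohept‑1‑ene | C=CCCCCCBr | starting material
8 | 1,6‑dibromohexane | BrCCCCCCBr | starting material
9 | 13‑bromotridec‑1‑ene | C=CCCCCCCCCCCCBr | intermediate
10 | 1‑(13‑bromotridecyl)‑3‑(methoxymethoxy)benzene | COCOc1cccc(CCCCCCCCCCCCCBr)c1 | intermediate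
11 | [3‑(13‑bromotridecyl)‑5‑(methoxymethoxy)phenyl]boronic acid | COCOc1cc(CCCCCCCCCCCCCBr)cc(c1)B(O)O | intermediate
12 | 5‑bromo‑2‑[3‑(13‑bromotridecyl)‑5‑(methoxymethoxy)phenoxy]‑1,3‑bis(methoxymethoxy)benzene | COCOc1cc(CCCCCCCCCCCCCBr)cc(c1)Oc1c(OCOC)cc(Br)cc1OCOC | intermediate
13 | 4‑[3‑(13‑bromotridecyl)‑5‑(methoxymethoxy)phenoxy]‑3,5‑bis(methoxymethoxy)benzaldehyde | COCOc1cc(CCCCCCCCCCCCCBr)cc(c1)Oc1c(OCOC)cc(C=O)cc1OCOC | intermediate
14 | (R)‑tris‑O‑MOM gravicycle (22‑membered cyclophane, (R)‑benzylic alcohol) | COCOc1cc2cc(c1)Oc1c(OCOC)cc(cc1OCOC)[C@H](O)CCCCCCCCCCCCC2 | intermediate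
15 | gravicycle, (R) | Oc1cc2cc(c1)Oc1c(O)cc(cc1O)[C@H](O)CCCCCCCCCCCCC2 | target

## Step count and risks

Total steps: 11. Longest linear sequence: 7 (for example 3‑bromophenol → steps 4, 6, 7, 8, 9, 10, 11; the resorcinol and chain branches are also 7).

Steps most likely to fail:

1. **Step 10 (macrocyclisation).** Risks are oligomerisation, reduction or elimination of the chain terminus, and insufficient or wrong‑sense enantioselectivity with an aryl aldehyde. Fallback: separate ring closure from stereocontrol. Build the chain two carbons shorter (5‑bromopent‑1‑ene in place of 7), convert the aldehyde to the aryl vinyl ketone (vinylMgBr, then DMP), exchange Br for I, and close the ring by a Porter‑type radical Giese macrocyclisation ((TMS)3SiH, AIBN, high dilution). Then reduce the macrocyclic aryl ketone with (S)‑Me‑CBS/BH3 to the (R)‑alcohol.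
2. **Step 8 (Chan–Lam coupling).** The phenol is doubly ortho‑substituted, and protodeboronation or homocoupling of 11 may win. Fallback: convert 11 into its aryl(2,4,6‑trimethoxyphenyl)iodonium salt and O‑arylate phenol 4 without metal (KOt‑Bu, THF, rt); this chemistry tolerates hindered phenols and transfers the less electron‑rich aryl group.
3. **Step 11 (deprotection).** The p‑aryloxybenzylic alcohol could ionise (racemisation, substitution or elimination) under Lewis or Brønsted acid. Fallback: change the protecting‑group plan to SEM ethers in steps 1 and 4 (same metalation, borylation and coupling chemistry) and unmask with fluoride (TBAF/DMPU or CsF), so no acid touches the carbinol.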